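**Strategy.** Everything rests on cutting the five-membered lactone ring between the carbonyl carbon C1 and aromatic carbon C7a (phthalide numbering). C7a is ortho to C3a, which carries the C3–O2 carbinol, and is flanked by the C7 methoxy group, so O2 can hold C1 as a phenyl carbonate and deliver it to an aryllithium at C7a. The key step, a bromine–lithium exchange-triggered Parham cyclisation of (S)-1-(2-bromo-3,5-dimethoxyphenyl)pentadec-14-enyl phenyl carbonate, should form C1–C7a and the complete phthalide in one operation, leaving untouched the C3 stereocenter set earlier by catalytic asymmetric alkylzinc addition. The methyl ketone is carried as a terminal alkene and unveiled last by Wacker oxidation.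

Key step: step 3

Assumptions: compounds 1 and 2 are taken as catalogue compounds; the stereocenter of the target as drawn is S (priorities O > aryl carbon > chain CH2 > H), and the side chain is (CH2)12C(=O)CH3.

**Step 1**
Reactants: 1 2-bromo-3,5-dimethoxybenzaldehyde; 2 tetradeca-1,13-diene
Product: 5 (S)-1-(2-bromo-3,5-dimethoxyphenyl)pentadec-14-en-1-ol, via alkyldiethylborane 3 (not isolated), via dialkylzinc 4 (not isolated)
Conditions: 2 (3 equiv per B–H), Et2BH (from BH3·SMe2 + 2 Et3B), 0 °C to rt; Et2Zn, 0 °C, then volatiles removed in vacuo; 1, Ti(OiPr)4 (2 equiv), (1R,2R)-1,2-bis(trifluoromethanesulfonamido)cyclohexane (8 mol %), toluene, −20 °C; aq. HCl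
Reagents that add atoms: none
Why: Anti-Markovnikov hydroboration of one terminal alkene of the excess diene, boron–zinc exchange and Ti(OiPr)4/chiral bis(sulfonamide)-catalysed enantioselective dialkylzinc addition to the aromatic aldehyde should give the secondary alcohol, the (1R,2R) ligand directing the primary alkyl group to the Si face of the aldehyde (as it does for benzaldehyde) and so setting the carbinol carbon as S, while the aryl bromide and the remote alkene are inert to the zinc reagent.

**Step 2**
Reactants: 5 (S)-1-(2-bromo-3,5-dimethoxyphenyl)pentadec-14-en-1-ol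
Product: 6 (S)-1-(2-bromo-3,5-dimethoxyphenyl)pentadec-14-en-1-yl phenyl carbonate
Conditions: PhOCOCl (1.3 equiv), pyridine, DMAP (cat.), CH2Cl2, 0 °C to rt
Reagents that add atoms: phenyl chloroformate, O=C(Cl)Oc1ccccc1
Why: Pyridine/DMAP-mediated O-acylation of the secondary benzylic alcohol by the chloroformate (mixed carbonate formation) takes place at oxygen only, so no bond to the stereocenter is broken and the S configuration is retained.

**Step 3**
Reactants: 6 (S)-1-(2-bromo-3,5-dimethoxyphenyl)pentadec-14-en-1-yl phenyl carbonate
Product: 9 (S)-5,7-dimethoxy-3-(tetradec-13-en-1-yl)isobenzofuran-1(3H)-one, via aryllithium 7 (not isolated), via tetrahedral alkoxide 8 (not isolated)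
Conditions: s-BuLi (1.05 equiv), THF/Et2O/pentane 4:1:1, −100 °C to −78 °C; sat. aq. NH4Cl
Reagents that add atoms: none
Why: Bromine–lithium exchange at C2 of the aryl ring (the future C7a), assisted by the flanking methoxy group, should give aryllithium 7, whose carbanion adds to the carbonate carbonyl held through O–C3–C3a, and tetrahedral alkoxide 8 then expels phenoxide, the best leaving group on that carbon, so the ring closed by the new C7a–C1 bond is retained as the lactone. The closest known reaction type is the Parham cyclisation (halogen–metal exchange followed by intramolecular acylation of the aryllithium by an ester, carbamate or carbonate), and low-temperature exchange next to an aryl ester is known from exchange-triggered anionic Fries rearrangements. The five-membered lactone ring (C7a, C1, O2, C3, C3a) closes in a 5-exo-trig mode. No stereocenter is formed, and C3 keeps its S configuration because no bond to it is made or broken and only 1.05 equiv of base is present, so the benzylic proton should not be removed. The step needs exchange to outrun addition of s-BuLi to the carbonate and intramolecular acylation to outrun intermolecular reaction; the hindered secondary alkyllithium, the very low temperature, the chelating ortho-methoxy group and the five-membered transition state should secure this, and the single equivalent leaves no alkyllithium to attack the lactone formed.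

**Step 4**
Reactants: 9 (S)-5,7-dimethoxy-3-(tetradec-13-en-1-yl)isobenzofuran-1(3H)-one
Product: 10 CJ-13,108, (S)-5,7-dimethoxy-3-(13-oxotetradecyl)isobenzofuran-1(3H)-one
Conditions: PdCl2 (10 mol %), CuCl (20 mol %), O2 (1 atm), DMF/H2O 7:1, rt
Reagents that add atoms: water, O
Why: Tsuji–Wacker oxidation, in which Markovnikov hydroxypalladation of the terminal alkene by water and β-hydride elimination should give the methyl ketone with O2/CuCl reoxidising palladium, under neutral conditions that leave the lactone, the aryl ethers and the remote C3 stereocenter untouched.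

**Compound list**
1 | 2-bromo-3,5-dimethoxybenzaldehyde | COc1cc(OC)c(Br)c(C=O)c1 | starting material
2 | tetradeca-1,13-diene | C=CCCCCCCCCCCCC=C | starting material
3 | diethyl(tetradec-13-en-1-yl)borane | CCB(CC)CCCCCCCCCCCCC=C | intermediate
4 | bis(tetradec-13-en-1-yl)zinc | C=CCCCCCCCCCCCC[Zn]CCCCCCCCCCCCC=C | intermediate
5 | (S)-1-(2-bromo-3,5-dimethoxyphenyl)pentadec-14-en-1-ol | COc1cc(OC)c(Br)c(c1)[C@H](CCCCCCCCCCCCC=C)O | intermediate
6 | (S)-1-(2-bromo-3,5-dimethoxyphenyl)pentadec-14-en-1-yl phenyl carbonate | COc1cc(OC)c(Br)c(c1)[C@H](CCCCCCCCCCCCC=C)OC(=O)Oc2ccccc2 | intermediate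
7 | aryllithium: (S)-1-(2-lithio-3,5-dimethoxyphenyl)pentadec-14-en-1-yl phenyl carbonate | COc1cc(OC)c([Li])c(c1)[C@H](CCCCCCCCCCCCC=C)OC(=O)Oc2ccccc2 | intermediate
8 | tetrahedral alkoxide: lithium (3S)-5,7-dimethoxy-1-phenoxy-3-(tetradec-13-en-1-yl)-1,3-dihydroisobenzofuran-1-olate, both configurations at C1 | COc1cc(OC)c2c(c1)[C@H](CCCCCCCCCCCCC=C)OC2(O[Li])Oc3ccccc3 | intermediate
9 | (S)-5,7-dimethoxy-3-(tetradec-13-en-1-yl)isobenzofuran-1(3H)-one | COc1cc(OC)c2c(c1)[C@H](CCCCCCCCCCCCC=C)OC2=O | intermediate
10 | CJ-13,108, (S)-5,7-dimethoxy-3-(13-oxotetradecyl)isobenzofuran-1(3H)-one | COc1cc(OC)c2c(c1)[C@H](CCCCCCCCCCCCC(C)=O)OC2=O | target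

Total step count: 4. Longest linear sequence: 4 steps (1 → 5 → 6 → 9 → 10).

**Steps most likely to fail**

Step 3. Addition of s-BuLi to the phenyl carbonate carbonyl may compete with bromine–lithium exchange, and the aryllithium may be protonated before it closes the ring, so that acyl transfer to carbon is lost. The fallback sets out from compound 5 and returns to the route at compound 9. The free bromo alcohol 5 would be subjected to palladium-catalysed carbonylative lactonisation (Pd(OAc)2, Xantphos, CO at 1 atm, Et3N, toluene, 90 °C). Oxidative addition into the C–Br bond, CO insertion and intramolecular alcoholysis of the acylpalladium by the benzylic hydroxyl should give 9 directly with the stereocenter untouched. Step 2 is then skipped (no new compound, F0).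

Step 1. The boron–zinc exchange may stay incomplete, so that ethyl groups are transferred to the aldehyde. Both ends of the diene may be hydroborated. The ortho-bromo aldehyde may be alkylated with poor facial selectivity. The fallback sets out from compound 1 and returns at compound 5, setting the stereocenter by ketone reduction instead of alkyl addition. Purchased 14-bromotetradec-1-ene and Mg in THF would give tetradec-13-enylmagnesium bromide F1, which adds to 1 at 0 °C to give racemic 1-(2-bromo-3,5-dimethoxyphenyl)pentadec-14-en-1-ol F2. Dess–Martin periodinane in CH2Cl2 would oxidise this to 1-(2-bromo-3,5-dimethoxyphenyl)pentadec-14-en-1-one F3. Noyori transfer hydrogenation with RuCl(p-cymene)[(S,S)-TsDPEN] in HCO2H/Et3N tolerates the alkene and the aryl bromide and should reduce the aryl ketone to the S alcohol 5.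

Step 4. The terminal double bond may migrate along the chain by palladium hydride addition and elimination before oxidation, giving internal ketones, and the lipophilic substrate may turn over slowly in aqueous DMF. The fallback sets out from compound 9 and returns at compound 10 through a radical rather than an organopalladium hydration. Mukaiyama hydration (Co(acac)2 cat., PhSiH3, O2, i-PrOH, rt) should give the Markovnikov alcohol (3S)-3-(13-hydroxytetradecyl)-5,7-dimethoxyisobenzofuran-1(3H)-one F4 as both epimers at the side-chain carbinol. Dess–Martin periodinane in CH2Cl2 would then oxidise it to 10.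

**Further compounds**
F0 | step 3 | none | none
F1 | step 1 | tetradec-13-enylmagnesium bromide | C=CCCCCCCCCCCCC[Mg]Br
F2 | step 1 | racemic 1-(2-bromo-3,5-dimethoxyphenyl)pentadec-14-en-1-ol | COc1cc(OC)c(Br)c(c1)C(O)CCCCCCCCCCCCC=C
F3 | step 1 | 1-(2-bromo-3,5-dimethoxyphenyl)pentadec-14-en-1-one | COc1cc(OC)c(Br)c(c1)C(=O)CCCCCCCCCCCCC=C
F4 | step 4 | (3S)-3-(13-hydroxytetradecyl)-5,7-dimethoxyisobenzofuran-1(3H)-one, both epimers at the side-chain carbinol | COc1cc(OC)c2c(c1)[C@H](CCCCCCCCCCCCC(C)O)OC2=O
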